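Retrosynthesis: the spiroketal is opened at the C5–O1 bond of ring A to a hydroxy enol ether in which ring B is a 4,5-dihydrofuran; the bond between the last CH2 of the hexyl chain and C2 is then cut, and both fragments are taken back to acyclic pieces.
Enabling feature: C2 is an oxygen-bearing CH standing 1,4 to the ketal carbon C5, so C2 can be an aldehyde carbon and C5 the oxygen-bearing sp2 carbon of a ring B enol ether (C5=C9); one C–C bond formation then gives the direct precursor of the 1,6-dioxaspiro[4.4]nonane.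
Forward: phthalide ring first (aryl ketone, transfer hydrogenation, ortho-bromination, carboxylation–lactonisation), ring B second (epoxide alkynylation, 5-endo-dig cycloisomerisation), then the chain CH2–C2 bond by catalytic asymmetric alkylzinc addition, and ring A last by spiroketalization.
Stereochemistry: phthalide C3 from the (S,S)-TsDPEN ruthenium catalyst; C7 from (S)-propylene oxide; C2 from the (1R,2R)-bis(triflamide) titanium catalyst of the key step; spiro C5 from a confined chiral Brønsted acid under kinetic control.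

Key step: step 9

Assumption: in the last step the (S,S)-enantiomer of the confined imidodiphosphoric acid is taken to be the one matched to the 5S spiro centre; if the sense of induction is the reverse, the (R,R)-enantiomer is used under the same conditions. The starting materials are taken to be commercially available.

Step 1
Reactants: 1 6-bromohex-1-ene; 2 3,5-dimethoxybenzonitrile
Product: 5 1-(3,5-dimethoxyphenyl)hept-6-en-1-one, via hex-5-en-1-ylmagnesium bromide 3 (not isolated), via N-bromomagnesio ketimine 4 (not isolated)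
Conditions: Mg, THF, rt; then 2, CuBr (2 mol%), THF, 60 °C; then 2 M HCl, rt
Reagents that add atoms: water, O
Why: Grignard addition to an aryl nitrile should stop at the N-magnesio imine, which aqueous acid hydrolyses to the aryl alkyl ketone; no stereocentre is formed.

Step 2
Reactants: 5 1-(3,5-dimethoxyphenyl)hept-6-en-1-one
Product: 6 (1S)-1-(3,5-dimethoxyphenyl)hept-6-en-1-ol
Conditions: RuCl(p-cymene)[(S,S)-TsDPEN] (1 mol%), HCO2H/Et3N (5:2), 30 °C
Reagents that add atoms: none
Why: Noyori asymmetric transfer hydrogenation of an aryl n-alkyl ketone, in which the (S,S)-catalyst is expected to give the (S)-carbinol as it does with acetophenone-type ketones, and which should leave the terminal alkene untouched.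

Step 3
Reactants: 6 (1S)-1-(3,5-dimethoxyphenyl)hept-6-en-1-ol
Product: 7 (1S)-1-(2-bromo-3,5-dimethoxyphenyl)hept-6-en-1-ol
Conditions: NBS (1.0 equiv), MeCN, −20 to 0 °C, dark
Reagents that add atoms: N-bromosuccinimide, O=C1CCC(=O)N1Br
Why: Electrophilic aromatic bromination should go to C2 of the aryl ring, which is ortho to one methoxy group and para to the other and less shielded than C4 between the two methoxy groups; the carbinol centre is not touched.

Step 4
Reactants: 7 (1S)-1-(2-bromo-3,5-dimethoxyphenyl)hept-6-en-1-ol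
Product: 11 (3S)-3-(hex-5-en-1-yl)-5,7-dimethoxyisobenzofuran-1(3H)-one, via dilithiated aryl alkoxide 8 (not isolated), via dilithium carboxylate alkoxide 9 (not isolated), via hydroxy acid 10 (not isolated)
Conditions: nBuLi (2.2 equiv), THF, −78 °C; CO2 (gas), −78 °C to rt; then 2 M HCl, rt
Reagents that add atoms: carbon dioxide, O=C=O
Why: Bromine–lithium exchange on the lithium alkoxide, carboxylation of the aryllithium and acid-induced lactonisation of the 2-(1-hydroxyalkyl)benzoic acid (5-exo-trig acyl substitution) should close the phthalide without touching the C–O bond of the stereocentre.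

Step 5
Reactants: 12 tert-butyldimethyl(pent-4-yn-1-yloxy)silane; 13 (S)-2-methyloxirane
Product: 15 (2S)-8-[(tert-butyldimethylsilyl)oxy]oct-4-yn-2-ol, via lithium alkynide 14 (not isolated)
Conditions: nBuLi, THF, −78 °C; BF3·OEt2, then 13, −78 °C; H2O
Reagents that add atoms: none
Why: BF3-promoted opening of a terminal epoxide by a lithium acetylide (Yamaguchi–Hirao alkynylation) occurs at the CH2 terminus, so the future C7 stereocentre is carried over unchanged from (S)-propylene oxide.

Step 6
Reactants: 15 (2S)-8-[(tert-butyldimethylsilyl)oxy]oct-4-yn-2-ol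
Product: 16 tert-butyldimethyl{3-[(5S)-5-methyl-4,5-dihydrofuran-2-yl]propoxy}silane
Conditions: PdCl2(PhCN)2 (2 mol%), Et2O, rt; then Et3N, filtration through basic Al2O3
Reagents that add atoms: none
Why: Divalent-palladium-catalysed 5-endo-dig hydroalkoxylation of a homopropargylic alcohol (anti-oxypalladation, then protodepalladation) should give the 2,3-dihydrofuran in which the distal alkyne carbon becomes the enol ether carbon (the future C5); the stereocentre is not involved.

Step 7
Reactants: 16 tert-butyldimethyl{3-[(5S)-5-methyl-4,5-dihydrofuran-2-yl]propoxy}silane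
Product: 17 3-[(5S)-5-methyl-4,5-dihydrofuran-2-yl]propan-1-ol
Conditions: Bu4NF, THF, 0 °C; H2O; Et3N-deactivated SiO2
Reagents that add atoms: none
Why: Fluoride cleavage of a primary silyl ether runs under basic conditions that the acid-labile enol ether should tolerate.

Step 8
Reactants: 17 3-[(5S)-5-methyl-4,5-dihydrofuran-2-yl]propan-1-ol
Product: 18 3-[(5S)-5-methyl-4,5-dihydrofuran-2-yl]propanal
Conditions: SO3·pyridine, DMSO, iPr2NEt, CH2Cl2, 0 °C
Reagents that add atoms: none
Why: Parikh–Doering oxidation keeps an amine base present throughout, so the primary alcohol should be oxidised to the aldehyde without exposing the enol ether to acid.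

Step 9
Reactants: 11 (3S)-3-(hex-5-en-1-yl)-5,7-dimethoxyisobenzofuran-1(3H)-one; 18 3-[(5S)-5-methyl-4,5-dihydrofuran-2-yl]propanal
Product: 22 (3S)-3-{(7S)-7-hydroxy-9-[(5S)-5-methyl-4,5-dihydrofuran-2-yl]nonyl}-5,7-dimethoxyisobenzofuran-1(3H)-one, via alkyldiethylborane 19 (not isolated), via dialkylzinc 20 (not isolated), via alkyl(trimethylsilylmethyl)zinc 21 (not isolated)
Conditions: 11 (1.5 equiv), Et2BH, Et2O, 0 °C to rt; Et2Zn (neat), 0 °C, volatiles removed in vacuo; Zn(CH2SiMe3)2, toluene; then 18, Ti(OiPr)4 (2 equiv), (1R,2R)-1,2-bis(trifluoromethanesulfonamido)cyclohexane (8 mol%), toluene, −20 °C; aq. NaHCO3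
Reagents that add atoms: none
Why: Anti-Markovnikov hydroboration of the terminal alkene of 11 and boron–zinc exchange turn the last chain carbon into a C(sp3)–Zn nucleophile, which the titanium bis(sulfonamide) complex transfers to the Si face of the aldehyde carbon of 18 (the future C2), so that the CH2–C2 bond and the C2 carbinol form in one event. The closest known reaction type is the catalytic asymmetric addition of functionalised diorganozincs, made from terminal alkenes by hydroboration and boron–zinc exchange, to aliphatic aldehydes under Ti(OiPr)4/trans-1,2-bis(triflamido)cyclohexane catalysis. No ring is closed in this step; ring A is left open, with the new O1–H placed so that it can later reach the enol ether carbon C5 of ring B in a five-membered closure. The new stereocentre (7S in 22, later C2) is set by the ligand alone, the (1R,2R)-enantiomer being the one expected to give Si-face attack, while the remote phthalide C3 and dihydrofuran C5 centres play no part. The step needs chemoselectivity for the aldehyde over the phthalide carbonyl and the acid-labile enol ether: the C–Zn bond should not add to the hindered, electron-rich aryl lactone, the CH2SiMe3 group on zinc is not transferred, Ti(OiPr)4 is too weak a Lewis acid to ionise a trisubstituted enol ether without a proton source, and the work-up is kept basic.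

Step 10
Reactants: 22 (3S)-3-{(7S)-7-hydroxy-9-[(5S)-5-methyl-4,5-dihydrofuran-2-yl]nonyl}-5,7-dimethoxyisobenzofuran-1(3H)-one
Product: 23 (3S)-5,7-dimethoxy-3-{6-[(2S,5S,7S)-7-methyl-1,6-dioxaspiro[4.4]nonan-2-yl]hexyl}isobenzofuran-1(3H)-one
Conditions: (S,S)-imidodiphosphoric acid built from two (S)-3,3′-bis(2,4,6-triethylphenyl)-BINOL units (5 mol%), 4 Å molecular sieves, MTBE, −35 °C; then Et3N
Reagents that add atoms: none
Why: Chiral Brønsted acid-catalysed spiroketalization of a hydroxy enol ether, in which protonation at C9 gives the ring B oxocarbenium ion paired with the chiral imidodiphosphate and O1 adds to C5 (5-exo-trig) inside the confined ion pair under kinetic control, so that the catalyst, and not the small thermodynamic bias expected at this spiro centre, should set 5S.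

Compound list
1 | 6-bromohex-1-ene | C=CCCCCBr | starting material
2 | 3,5-dimethoxybenzonitrile | N#Cc1cc(OC)cc(OC)c1 | starting material
3 | hex-5-en-1-ylmagnesium bromide | C=CCCCC[Mg]Br | intermediate
4 | N-(bromomagnesio)-1-(3,5-dimethoxyphenyl)hept-6-en-1-imine | C=CCCCCC(=N[Mg]Br)c1cc(OC)cc(OC)c1 | intermediate
5 | 1-(3,5-dimethoxyphenyl)hept-6-en-1-one | C=CCCCCC(=O)c1cc(OC)cc(OC)c1 | intermediate
6 | (1S)-1-(3,5-dimethoxyphenyl)hept-6-en-1-ol | C=CCCCC[C@H](O)c1cc(OC)cc(OC)c1 | intermediate
7 | (1S)-1-(2-bromo-3,5-dimethoxyphenyl)hept-6-en-1-ol | C=CCCCC[C@H](O)c1cc(OC)cc(OC)c1Br | intermediate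
8 | lithium (1S)-1-(2-lithio-3,5-dimethoxyphenyl)hept-6-en-1-olate | C=CCCCC[C@H](O[Li])c1cc(OC)cc(OC)c1[Li] | intermediate
9 | dilithium 2-[(1S)-1-oxidohept-6-en-1-yl]-4,6-dimethoxybenzoate | C=CCCCC[C@H](O[Li])c1cc(OC)cc(OC)c1C(=O)O[Li] | intermediate
10 | 2-[(1S)-1-hydroxyhept-6-en-1-yl]-4,6-dimethoxybenzoic acid | C=CCCCC[C@H](O)c1cc(OC)cc(OC)c1C(=O)O | intermediate
11 | (3S)-3-(hex-5-en-1-yl)-5,7-dimethoxyisobenzofuran-1(3H)-one | COc1cc(OC)c2c(c1)[C@H](CCCCC=C)OC2=O | intermediate
12 | tert-butyldimethyl(pent-4-yn-1-yloxy)silane | C#CCCCO[Si](C)(C)C(C)(C)C | starting material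
13 | (S)-2-methyloxirane [(S)-propylene oxide] | C[C@H]1CO1 | starting material
14 | lithium 5-[(tert-butyldimethylsilyl)oxy]pent-1-yn-1-ide | [Li]C#CCCCO[Si](C)(C)C(C)(C)C | intermediate
15 | (2S)-8-[(tert-butyldimethylsilyl)oxy]oct-4-yn-2-ol | C[C@H](O)CC#CCCCO[Si](C)(C)C(C)(C)C | intermediate
16 | tert-butyldimethyl{3-[(5S)-5-methyl-4,5-dihydrofuran-2-yl]propoxy}silane | C[C@H]1CC=C(CCCO[Si](C)(C)C(C)(C)C)O1 | intermediate
17 | 3-[(5S)-5-methyl-4,5-dihydrofuran-2-yl]propan-1-ol | C[C@H]1CC=C(CCCO)O1 | intermediate
18 | 3-[(5S)-5-methyl-4,5-dihydrofuran-2-yl]propanal | C[C@H]1CC=C(CCC=O)O1 | intermediate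
19 | (3S)-3-[6-(diethylboranyl)hexyl]-5,7-dimethoxyisobenzofuran-1(3H)-one | COc1cc(OC)c2c(c1)[C@H](CCCCCCB(CC)CC)OC2=O | intermediate
20 | bis{6-[(1S)-4,6-dimethoxy-3-oxo-1,3-dihydroisobenzofuran-1-yl]hexyl}zinc | COc1cc(OC)c2c(c1)[C@H](CCCCCC[Zn]CCCCCC[C@@H]1OC(=O)c3c(OC)cc(OC)cc31)OC2=O | intermediate
21 | {6-[(1S)-4,6-dimethoxy-3-oxo-1,3-dihydroisobenzofuran-1-yl]hexyl}[(trimethylsilyl)methyl]zinc | COc1cc(OC)c2c(c1)[C@H](CCCCCC[Zn]C[Si](C)(C)C)OC2=O | intermediate
22 | (3S)-3-{(7S)-7-hydroxy-9-[(5S)-5-methyl-4,5-dihydrofuran-2-yl]nonyl}-5,7-dimethoxyisobenzofuran-1(3H)-one | COc1cc(OC)c2c(c1)[C@H](CCCCCC[C@H](O)CCC1=CC[C@H](C)O1)OC2=O | intermediate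
23 | (3S)-5,7-dimethoxy-3-{6-[(2S,5S,7S)-7-methyl-1,6-dioxaspiro[4.4]nonan-2-yl]hexyl}isobenzofuran-1(3H)-one | COc1cc(OC)c2c(c1)[C@H](CCCCCC[C@H]1CC[C@]3(CC[C@H](C)O3)O1)OC2=O | target

Total step count: 10. Longest linear sequence: 6 steps (steps 1–4, 9, 10; steps 5–8, 9, 10 are equally long).

Steps most likely to fail

Step 10. The addition of O1 to the ring B oxocarbenium ion may show poor facial selectivity with this secondary alcohol, or 22 may cyclise without the catalyst during handling; either process would give both C5 epimers. The fallback sets out from 22 and uses thermodynamic control with recycling: camphorsulfonic acid (cat.) in CH2Cl2 at rt should give 23 together with its spiro epimer, (3S)-5,7-dimethoxy-3-{6-[(2S,5R,7S)-7-methyl-1,6-dioxaspiro[4.4]nonan-2-yl]hexyl}isobenzofuran-1(3H)-one F1. The two are separated by preparative HPLC, and F1 is returned to the same acid for re-equilibration, so that the material converges on 23.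

Step 9. The enol ether of 18 may be lost under the titanium Lewis acid (hydrolysis or premature, uncontrolled ring closure), or incomplete boron–zinc exchange may lead to competing ethyl transfer. The fallback sets out from 17 and 11 and forms the same bond by lithiation–borylation, which is basic throughout. Alcohol 17 is converted with iPr2NCOCl and NaH (THF) into 3-[(5S)-5-methyl-4,5-dihydrofuran-2-yl]propyl N,N-diisopropylcarbamate F2. Alkene 11 is hydroborated with pinacolborane ([Ir(cod)Cl]2/dppe cat., CH2Cl2) to the pinacol boronate (3S)-5,7-dimethoxy-3-[6-(4,4,5,5-tetramethyl-1,3,2-dioxaborolan-2-yl)hexyl]isobenzofuran-1(3H)-one F3. Carbamate F2 is deprotonated with sBuLi/(−)-sparteine (Et2O, −78 °C) to the (1S)-1-lithio carbamate F4, which is trapped by a slight excess of F3 as the lithium boronate complex F5. On warming, 1,2-migration of the hexyl group with loss of the carbamate should give the secondary boronic ester (3S)-5,7-dimethoxy-3-{(7S)-9-[(5S)-5-methyl-4,5-dihydrofuran-2-yl]-7-(4,4,5,5-tetramethyl-1,3,2-dioxaborolan-2-yl)nonyl}isobenzofuran-1(3H)-one F6. Oxidation with NaBO3·4H2O (THF/H2O) proceeds with retention and rejoins the route at 22.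

Step 6. Unreacted alcohol may add intermolecularly to the enol ether as it forms (mixed ketals), or the product may be hydrated to the γ-hydroxy ketone, instead of clean 5-endo-dig closure. The fallback sets out from 13 and builds the substituted enol ether by alkylation of a metalated dihydrofuran. LiC≡CH·ethylenediamine (DMSO) opens 13 to (S)-pent-4-yn-2-ol F7. (Et3N)Mo(CO)5, generated by irradiation of Mo(CO)6 in Et3N/Et2O, should cycloisomerise F7 through its vinylidene complex to (2S)-2-methyl-2,3-dihydrofuran F8. tBuLi (THF, −78 to 0 °C) lithiates the enol ether CH of F8 to [(5S)-5-methyl-4,5-dihydrofuran-2-yl]lithium F9, and alkylation with tert-butyl(3-iodopropoxy)dimethylsilane F10 rejoins the route at 16.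

Further compounds
F1 | step 10 | (3S)-5,7-dimethoxy-3-{6-[(2S,5R,7S)-7-methyl-1,6-dioxaspiro[4.4]nonan-2-yl]hexyl}isobenzofuran-1(3H)-one | COc1cc(OC)c2c(c1)[C@H](CCCCCC[C@H]1CC[C@@]3(CC[C@H](C)O3)O1)OC2=O
F2 | step 9 | 3-[(5S)-5-methyl-4,5-dihydrofuran-2-yl]propyl N,N-diisopropylcarbamate | CC(C)N(C(C)C)C(=O)OCCCC1=CC[C@H](C)O1
F3 | step 9 | (3S)-5,7-dimethoxy-3-[6-(4,4,5,5-tetramethyl-1,3,2-dioxaborolan-2-yl)hexyl]isobenzofuran-1(3H)-one | COc1cc(OC)c2c(c1)[C@H](CCCCCCB3OC(C)(C)C(C)(C)O3)OC2=O
F4 | step 9 | (1S)-1-lithio-3-[(5S)-5-methyl-4,5-dihydrofuran-2-yl]propyl N,N-diisopropylcarbamate | CC(C)N(C(C)C)C(=O)O[C@@H]([Li])CCC1=CC[C@H](C)O1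
F5 | step 9 | lithium boronate complex of F3 carrying the (1S)-1-(diisopropylcarbamoyloxy)-3-[(5S)-5-methyl-4,5-dihydrofuran-2-yl]propyl group on boron | COc1cc(OC)c2c(c1)[C@H](CCCCCC[B-]3(OC(C)(C)C(C)(C)O3)[C@H](OC(=O)N(C(C)C)C(C)C)CCC4=CC[C@H](C)O4)OC2=O.[Li+]
F6 | step 9 | (3S)-5,7-dimethoxy-3-{(7S)-9-[(5S)-5-methyl-4,5-dihydrofuran-2-yl]-7-(4,4,5,5-tetramethyl-1,3,2-dioxaborolan-2-yl)nonyl}isobenzofuran-1(3H)-one | COc1cc(OC)c2c(c1)[C@H](CCCCCC[C@H](B3OC(C)(C)C(C)(C)O3)CCC4=CC[C@H](C)O4)OC2=O
F7 | step 6 | (S)-pent-4-yn-2-ol | C[C@H](O)CC#C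
F8 | step 6 | (2S)-2-methyl-2,3-dihydrofuran | C[C@H]1CC=CO1
F9 | step 6 | [(5S)-5-methyl-4,5-dihydrofuran-2-yl]lithium | C[C@H]1CC=C([Li])O1
F10 | step 6 | tert-butyl(3-iodopropoxy)dimethylsilane | CC(C)(C)[Si](C)(C)OCCCI
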